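**Retrosynthetic overview**
1. The target comes from its bis-benzyl form (2-O-benzyl ether on the A ring, benzyl ester on the B ring). Both benzyl groups are removed in one final hydrogenolysis.
2. Both Ar–CH2C(O)C5H11 bonds are cut at once. The forward reaction is a twofold ester-directed ortho C–H acylmethylation (new step) of a side-chain-free depside with a hexanoyl-derived sulfoxonium ylide.
3. The depside acyl C–O bond is cut to give 2-(benzyloxy)-4-methoxybenzoic acid and benzyl 4-hydroxy-2-methoxybenzoate.
4. These two come from commercial 2-hydroxy-4-methoxybenzoic acid and 4-hydroxy-2-methoxybenzoic acid. The ylide comes from hexanoyl chloride and trimethylsulfoxonium iodide.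
5. No ring is formed, because both benzene rings are bought intact.

Assumption: the target SMILES has no stereocentre and no stereogenic double bond, so the compound is achiral and no step needs stereocontrol.

**Step 1**
Reactants: 1 trimethylsulfoxonium iodide; 2 hexanoyl chloride
Product: 4 1-[dimethyl(oxo)-λ6-sulfanylidene]heptan-2-one, via dimethylsulfoxonium methylide 3 (not isolated)
Conditions: 1 (3 equiv), KOtBu (3 equiv), THF, reflux, 2 h; then 2 (1 equiv), 0 °C to rt
Reagents that add atoms: none
Why: Corey–Chaykovsky-type C-acylation of the unstabilised methylide by the acid chloride, after which a second equivalent of methylide removes the acidic α-proton to give the stable β-keto sulfoxonium ylide; no stereocentre is formed.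

**Step 2**
Reactants: 5 2-hydroxy-4-methoxybenzoic acid
Product: 6 benzyl 2-(benzyloxy)-4-methoxybenzoate
Conditions: BnBr (2.3 equiv), K2CO3 (3 equiv), DMF, 60 °C
Reagents that add atoms: benzyl bromide, BrCc1ccccc1
Why: Williamson etherification of the phenoxide and SN2 alkylation of the carboxylate take place in one pot with a reactive benzylic halide.

**Step 3**
Reactants: 6 benzyl 2-(benzyloxy)-4-methoxybenzoate
Product: 7 2-(benzyloxy)-4-methoxybenzoic acid
Conditions: KOH (4 equiv), 1,4-dioxane–H2O 2:1, 80 °C; then 1 M HCl, 0 °C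
Reagents that add atoms: potassium hydroxide, [K+].[OH-]
Why: BAc2 saponification of a benzoate with only one ortho substituent, in which the aryl benzyl and aryl methyl ethers are inert to hydroxide.

**Step 4**
Reactants: 8 4-hydroxy-2-methoxybenzoic acid
Product: 9 benzyl 4-hydroxy-2-methoxybenzoate
Conditions: BnBr (1.05 equiv), KHCO3 (1.2 equiv), DMF, 40 °C
Reagents that add atoms: benzyl bromide, BrCc1ccccc1
Why: Chemoselective carboxylate SN2 alkylation, because hydrogencarbonate deprotonates only the CO2H (pKa about 4) and leaves the phenol (pKa about 9) protonated and free.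

**Step 5**
Reactants: 7 2-(benzyloxy)-4-methoxybenzoic acid; 9 benzyl 4-hydroxy-2-methoxybenzoate
Product: 11 benzyl 4-{[2-(benzyloxy)-4-methoxybenzoyl]oxy}-2-methoxybenzoate, via 2-(benzyloxy)-4-methoxybenzoyl chloride 10 (not isolated)
Conditions: 7, (COCl)2 (1.3 equiv), DMF (cat.), CH2Cl2, 0 °C to rt, evaporate; then 9 (1.0 equiv), Et3N (1.5 equiv), DMAP (10 mol %), CH2Cl2, 0 °C to rt
Reagents that add atoms: none
Why: Vilsmeier-catalysed acid chloride formation is followed by DMAP-catalysed O-acylation of the only free OH in 9, and no enolisable ketone is yet present that could divert the acyl donor to an isocoumarin.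

**Step 6**
Reactants: 11 benzyl 4-{[2-(benzyloxy)-4-methoxybenzoyl]oxy}-2-methoxybenzoate; 4 1-[dimethyl(oxo)-λ6-sulfanylidene]heptan-2-one (3 equiv)
Product: 14 benzyl 4-{[2-(benzyloxy)-4-methoxy-6-(2-oxoheptyl)benzoyl]oxy}-2-methoxy-6-(2-oxoheptyl)benzoate, via A-ring monoketone 12 (not isolated), via B-ring monoketone 13 (not isolated)
Conditions: [Cp*IrCl2]2 (5 mol %), AgNTf2 (20 mol %), NaOPiv (20 mol %), PivOH (40 mol %), 4 added by syringe pump over 6 h, DCE–HFIP 4:1, 60 °C, Ar
Reagents that add atoms: none
Why: Proposed new method: a cationic Cp*Ir(III) pivalate binds the carbonyl O of each benzoate ester (aryl ester on the A ring, benzyl ester on the B ring), carboxylate-assisted CMD cleaves the only free ortho C–H (C6 and C6'; the other ortho site carries OBn or OMe, so the reaction stops at one insertion per ring) to give a five-membered iridacycle, ylide 4 binds through carbon and loses DMSO to give an Ir α-oxo-carbene, 1,1-migratory insertion makes the Ar–CH bond, and PivOH protodemetalates the resulting Ir enolate before it can O-acylate, releasing ArCH2C(O)C5H11; the closest known reaction types are Cp*Rh(III)/Ir(III) C–H acylmethylation with sulfoxonium ylides under N-donor or free carboxylic acid direction (the latter ending in isocoumarins) and Cp*Ir(III) C–H amidation directed by simple benzoate esters, while to my knowledge the new elements are a plain ester as the sole directing group for carbene insertion, stopping at the open keto ester in a buffered medium free of strong acid, and the twofold use on a depside; no stereocentre is formed.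

**Step 7**
Reactants: 14 benzyl 4-{[2-(benzyloxy)-4-methoxy-6-(2-oxoheptyl)benzoyl]oxy}-2-methoxy-6-(2-oxoheptyl)benzoate
Product: 15 4-{[2-hydroxy-4-methoxy-6-(2-oxoheptyl)benzoyl]oxy}-2-methoxy-6-(2-oxoheptyl)benzoic acid (target)
Conditions: H2 (1 atm), 10 % Pd/C, EtOAc, rt
Reagents that add atoms: none
Why: Neutral heterogeneous hydrogenolysis cleaves both benzylic C–O bonds, while the non-conjugated ketones, the aryl ester and the methyl ethers are inert at 1 atm, so neither acid nor base can trigger depside cleavage or isocoumarin formation.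

**Compound list**
1 | trimethylsulfoxonium iodide | C[S+](C)(C)=O.[I-] | starting material
2 | hexanoyl chloride | CCCCCC(=O)Cl | starting material
3 | dimethylsulfoxonium methylide | C=S(C)(C)=O | intermediate
4 | 1-[dimethyl(oxo)-λ6-sulfanylidene]heptan-2-one | CCCCCC(=O)C=S(C)(C)=O | intermediate
5 | 2-hydroxy-4-methoxybenzoic acid | COc1ccc(C(=O)O)c(O)c1 | starting material
6 | benzyl 2-(benzyloxy)-4-methoxybenzoate | COc1ccc(C(=O)OCc2ccccc2)c(OCc2ccccc2)c1 | intermediate
7 | 2-(benzyloxy)-4-methoxybenzoic acid | COc1ccc(C(=O)O)c(OCc2ccccc2)c1 | intermediate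
8 | 4-hydroxy-2-methoxybenzoic acid | COc1cc(O)ccc1C(=O)O | starting material
9 | benzyl 4-hydroxy-2-methoxybenzoate | COc1cc(O)ccc1C(=O)OCc1ccccc1 | intermediate
10 | 2-(benzyloxy)-4-methoxybenzoyl chloride | COc1ccc(C(=O)Cl)c(OCc2ccccc2)c1 | intermediate
11 | benzyl 4-{[2-(benzyloxy)-4-methoxybenzoyl]oxy}-2-methoxybenzoate | COc1ccc(C(=O)Oc2ccc(C(=O)OCc3ccccc3)c(OC)c2)c(OCc2ccccc2)c1 | intermediate
12 | benzyl 4-{[2-(benzyloxy)-4-methoxy-6-(2-oxoheptyl)benzoyl]oxy}-2-methoxybenzoate | CCCCCC(=O)Cc1cc(OC)cc(OCc2ccccc2)c1C(=O)Oc1ccc(C(=O)OCc2ccccc2)c(OC)c1 | intermediate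
13 | benzyl 4-{[2-(benzyloxy)-4-methoxybenzoyl]oxy}-2-methoxy-6-(2-oxoheptyl)benzoate | COc1ccc(C(=O)Oc2cc(CC(=O)CCCCC)c(C(=O)OCc3ccccc3)c(OC)c2)c(OCc2ccccc2)c1 | intermediate
14 | benzyl 4-{[2-(benzyloxy)-4-methoxy-6-(2-oxoheptyl)benzoyl]oxy}-2-methoxy-6-(2-oxoheptyl)benzoate | CCCCCC(=O)Cc1cc(OC)cc(OCc2ccccc2)c1C(=O)Oc1cc(CC(=O)CCCCC)c(C(=O)OCc2ccccc2)c(OC)c1 | intermediate
15 | 4-{[2-hydroxy-4-methoxy-6-(2-oxoheptyl)benzoyl]oxy}-2-methoxy-6-(2-oxoheptyl)benzoic acid | CCCCCC(=O)Cc1cc(OC)cc(O)c1C(=O)Oc1cc(CC(=O)CCCCC)c(C(=O)O)c(OC)c1 | target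

**Total step count:** 7. **Longest linear sequence:** 5 (steps 2, 3, 5, 6, 7).

**Three steps most likely to fail**

**Step 6 (the proposed new step).**
- The ester carbonyls are weak donors, and ylide 4 or released DMSO may displace them from iridium.
- The second insertion may stall at 12 or 13.
- The A-ring carbonyl could direct metalation into the B ring through a six-membered metallacycle.
- The keto aryl ester could collapse to an isocoumarin with loss of the B-ring phenol.

The fallback uses only known chemistry. It sets out from acids 7 and 8 together with ylide 4, and it comes back at 14.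
- Carboxylate-directed Cp*Rh(III) C–H acylmethylation with cyclocondensation of 7 and 4 ([Cp*RhCl2]2, AgSbF6, NaOAc, DCE, 100 °C) gives 8-(benzyloxy)-6-methoxy-3-pentyl-1H-isochromen-1-one F1.
- KOH in aqueous EtOH followed by cold acidification opens it to 2-(benzyloxy)-4-methoxy-6-(2-oxoheptyl)benzoic acid F2.
- The same annulation on 8 gives 6-hydroxy-8-methoxy-3-pentyl-1H-isochromen-1-one F3.
- Alkaline opening of that lactone gives 4-hydroxy-2-methoxy-6-(2-oxoheptyl)benzoic acid F4.
- BnBr/KHCO3 in DMF converts it to benzyl 4-hydroxy-2-methoxy-6-(2-oxoheptyl)benzoate F5.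
- The keto acid and the keto phenol are then joined with DCC in toluene at rt. This base-free carbodiimide protocol is established for keto-depsides and delivers 14.

**Step 5.** The o-benzyloxy acid chloride 10 can lose its benzyl group on standing, and phenol 9 is a poor nucleophile because of its para ester.

The fallback makes the other C–O bond of the ester, the aryl C–O bond instead of the acyl C–O bond. It sets out from 7 and comes back at 11.
- Commercial 4-borono-2-methoxybenzoic acid is benzylated at the carboxylate (BnBr, KHCO3, DMF) to [4-(benzyloxycarbonyl)-3-methoxyphenyl]boronic acid F6.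
- Acid 7 is then O-arylated with it under Cu(OTf)2-mediated Chan–Lam conditions (urea, EtOAc, 60 °C, air) to give 11.

**Step 7.** Traces of sulfur species carried over from step 6 can poison Pd/C, and the product keto acid does not tolerate long reaction times or heating.

The fallback replaces surface hydrogenolysis by Lewis-acid benzyl-cation transfer. It sets out from 14 and comes back at 15.
- BCl3 (4 equiv) and pentamethylbenzene (6 equiv) in CH2Cl2 at −78 °C transfer both O-benzyl groups to the arene scavenger.
- At this temperature the methyl ethers are not touched, and a cold aqueous quench gives 15.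
- This fallback makes no new compound (F0).

**Further compounds**
F1 | step 6 | 8-(benzyloxy)-6-methoxy-3-pentyl-1H-isochromen-1-one | CCCCCc1cc2cc(OC)cc(OCc3ccccc3)c2c(=O)o1
F2 | step 6 | 2-(benzyloxy)-4-methoxy-6-(2-oxoheptyl)benzoic acid | CCCCCC(=O)Cc1cc(OC)cc(OCc2ccccc2)c1C(=O)O
F3 | step 6 | 6-hydroxy-8-methoxy-3-pentyl-1H-isochromen-1-one | CCCCCc1cc2cc(O)cc(OC)c2c(=O)o1
F4 | step 6 | 4-hydroxy-2-methoxy-6-(2-oxoheptyl)benzoic acid | CCCCCC(=O)Cc1cc(O)cc(OC)c1C(=O)O
F5 | step 6 | benzyl 4-hydroxy-2-methoxy-6-(2-oxoheptyl)benzoate | CCCCCC(=O)Cc1cc(O)cc(OC)c1C(=O)OCc1ccccc1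
F6 | step 5 | [4-(benzyloxycarbonyl)-3-methoxyphenyl]boronic acid | COc1cc(B(O)O)ccc1C(=O)OCc1ccccc1
F0 | step 7 | none | none
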